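## The problem

Compound 12 is built from two hexasubstituted benzene rings that share one methylene carbon. Ring A (C1 propionyl, C2 OH, C3 CH3, C4 OH, C5 bridge, C6 OH) and ring B (C1' bridge, C2' OH, C3' propionyl, C4' OH, C5' CH3, C6' OCH3) are the same C-methyl propionylphloroglucinol, apart from one methyl ether on the ring-B oxygen para to the ketone. There is no stereocentre, so the task is purely constitutional: six substituents in the right order on each ring, and two almost identical, very nucleophilic rings joined through one carbon without homo-coupling. Condensing two phenolic monomers with a one-carbon electrophile would give a statistical set of dimers, and a bridge flanked by free phenols on both rings changes partners in base through quinone methides and can be cut by strong acid through ipso protonation. The free acylphloroglucinol is also easily oxidised as its polyanion, and the single methyl ether has to survive whatever frees the other five oxygens. The feature that offers a way round the coupling problem lies in ring A: C1, which carries the propionyl group, sits between the two C–OH carbons C2 and C6, and C3 carries a methyl group. If the C3–C4 bond is opened, C2, C3 and the ring methyl become a second propionyl group on the same carbon as the first. The open chain then has two identical propionyl arms, either of which closes to the same ring, while C5 with the bridge and all of ring B sits on a malonate-type carbon.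

## Retrosynthesis

**12 ⇒ 11.** The last operation is cleavage of two O–CH3 bonds, those at C2' and C4' on either side of the ring-B ketone. Carrying ring B as its trimethyl ether 11 is preferred to differentiated protection for three reasons. All three oxygens then come from one cheap arene. Ring B has no phenoxide during the basic ring closure and so cannot enter bridge exchange. The two ethers to be removed are the two a Lewis acid can reach by chelation to the C3' carbonyl, whereas the C6' ether has no such anchor. The forward reaction has to stop after exactly two cleavages on a crowded ring.

**11 ⇒ 10.** Ring A is opened at C3–C4, the bond between the methyl-bearing carbon and the neighbouring C–OH carbon, to give the open-chain keto ester 10. Chain C1 (ester) becomes ring C4, C2 (bearing the benzyl group) ring C5, C3 ring C6, C4 (the triacylmethane carbon) ring C1, C5 ring C2, C6 ring C3 and C7 the ring methyl.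

- Cutting the ring-to-bridge bond instead would return to the coupling of two phloroglucinols.
- The classical polyketide cut at C1–C2 or C1–C6 would use a doubly activated nucleophile and is in that respect the easier condensation. Its chain, however, is an unsymmetrical, doubly branched triketo ester that can also close by aldol condensation to a resorcinol and must be built linearly.
- The C3–C4 cut is the only one that gives two equivalent nucleophilic arms, leaves no aldol mode (every other carbonyl is 1,3 to the nucleophilic carbons), and keeps the very acidic triacylmethane carbon away from the ester.

The price is a singly activated nucleophile and an acidic C–H next to the ester. A fully deprotonated chain would be inert because the ester would itself be an enolate. The closure is therefore planned under equilibrating, non-nucleophilic alkoxide conditions, with aromatisation as the irreversible exit.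

**10 ⇒ 9 + 8.** The chain is cut at C3–C4, between the malonyl carbonyl and the triacylmethane carbon. This is the C-acylation of the symmetric diketone 8 by acid chloride 9, which is made from half-ester 7. Because 8 is symmetric, there is one nucleophilic carbon and no regiochemical choice; an unsymmetric diketone would not offer this. The forward step must deliver C- rather than O-acylation with an α-branched acid chloride, which is the role of the magnesium chelate of 8.

**7 ⇒ 6 ⇒ 4 + 5.** Half-ester 7 comes from diester 6 by hydrolysis of one of two equivalent esters. Diester 6 is cut at the bond between the bridge carbon and the malonate carbon, giving benzylic chloride 4 and dimethyl malonate 5. The ring union of the target is thereby reduced to a malonate alkylation, which cannot produce a homo-dimer.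

**4 ⇒ 3 ⇒ 1 + 2.** The chloromethyl carbon and the propionyl group are removed in turn from ring B, leading to 2,4,6-trimethoxytoluene 1 and propionyl chloride 2. The two free positions of 1 are equivalent, and 3 has only one position left, so neither substitution has a regiochemical alternative. Acylation comes first so that the reactive benzylic chloride is formed on a ring already tempered by the ketone.

## Roads not taken

**Alternative 1:** Here the ring-to-oxygen and ring-to-propionyl bonds of one aromatic ring are cut together. In the forward step a fluoride source releases an aryne from silyl triflate A2; propionic acid A3 adds through oxygen at the carbon remote from the flanking methoxy group, and the aryl anion takes the acyl group to give hydroxy ketone A1.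

- Merits: a free ortho-hydroxy ketone is set in one operation, with regiochemistry dictated by the methoxy group next to the triple bond. A1 needs only a single chelation-assisted ether cleavage on a pentasubstituted ring to reach the ring-B monomer A4. That is an easier selectivity problem than the double cleavage on the hexasubstituted ring of 11, and in this respect the alternative is better.
- Weak points: A2 itself takes several steps from a phenol. A1 differs from compound 3 only in one O-methyl group, and 3 is available in one Friedel–Crafts step. Above all, the aryne step does not address the bridge or the second ring, so the unsymmetrical union of two phloroglucinols remains to be solved after it.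
- Comparison: the chosen plan accepts the harder demethylation at the end, and in exchange the bridge is installed by a malonate alkylation and ring A is built around it.

**Alternative 2:** Ring A is taken apart into a four-carbon vinylketene unit and a two-carbon alkyne. In the forward step cyclobutenone A6, which already carries the ring-B benzyl group, opens thermally, adds to siloxyalkyne A7 and, after ring opening and six-electron closure, gives the pentasubstituted phenol A5.

- Merits: it is convergent, fully regiocontrolled and runs under neutral thermal conditions, with the bridge in place and no polyanion or strong base. In this it is superior to the Claisen closure, whose outcome depends on a delicate balance of anions.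
- Weak points: A5 carries neither propionyl group. Two Friedel–Crafts acylations would have to be run on a diarylmethane whose rings are both still undeactivated, the situation in which acid-induced loss or migration of the bridge is most likely. Three kinds of oxygen protection (ethyl, silyl, methyl) must be removed while one methyl ether is kept. A6 and A7 each need several steps, and the benzylic halide needed for A6 has no acyl group to moderate its lability.
- Comparison: the chosen plan has both ketones in place before the bridge meets any Lewis acid and needs seven steps in all; its ring closure is less certain than the benzannulation.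

**Alternative 3:** The methoxy ring is cut into a 1,3-dioxygenated diene and an acylalkyne. In the forward step the silyl ketene acetal diene A9 adds to ynone A10 and aromatises with loss of the acetal methoxy group to give ketone A8.

- Merits: the para methoxyl is differentiated from the outset. The only ether to cleave afterwards is an ethyl ether ortho to the ketone, which gives A4 with ordinary chelation selectivity, and no selective demethylation among three methyl ethers is needed. This is the alternative's real advantage over the chosen endgame.
- Weak points: A9 and A10 each have to be prepared, so several steps go into a monomer that a one-step acylation of 1 approaches closely. As in Alternative 1, the bridge and ring A are left for a later coupling of two phenols.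
- Comparison: the chosen plan is shorter and has solved the ring union by step 3; its oxygen differentiation is postponed to the last step and is less secure.

Key step: step 6

Remark on the chemistry: the target has no stereocentre. Compounds 7, 9 and 10 carry one stereocentre at the future ring carbon C5, are used as racemates, and lose it on aromatisation. Triacylmethane 10 is drawn as the triketo tautomer although it will exist largely as a chelated enol.

## Route

Step 1
Reactants: 1 2,4,6-trimethoxytoluene; 2 propionyl chloride
Product: 3 1-(2,4,6-trimethoxy-3-methylphenyl)propan-1-one
Conditions: EtCOCl (1.05 equiv), SnCl4 (1.1 equiv), CH2Cl2, −20 → 0 °C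
Reagents that add atoms: none
Why: Friedel–Crafts acylation; the two free positions of 1 are equivalent and each is activated by two ortho and one para methoxy groups, a mild Lewis acid at low temperature avoids chelation-assisted demethylation, and the twisted ketone product resists a second acylation.

Step 2
Reactants: 3 1-(2,4,6-trimethoxy-3-methylphenyl)propan-1-one
Product: 4 1-[3-(chloromethyl)-2,4,6-trimethoxy-5-methylphenyl]propan-1-one
Conditions: (CH2O)n (3 equiv), HCl (4 M in 1,4-dioxane, excess), AcOH, 10 °C → rt; used crude
Reagents that add atoms: formaldehyde (as paraformaldehyde), C=O; hydrogen chloride, Cl
Why: Blanc chloromethylation (electrophilic aromatic substitution) at the only free ring position, which lies between two methoxy groups and para to the third; the ketone tempers the ring, and excess formaldehyde and HCl at low temperature hold back diarylmethane formation.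

Step 3
Reactants: 4 1-[3-(chloromethyl)-2,4,6-trimethoxy-5-methylphenyl]propan-1-one; 5 dimethyl malonate
Product: 6 dimethyl 2-[(2,4,6-trimethoxy-3-methyl-5-propanoylphenyl)methyl]propanedioate
Conditions: 5 (3 equiv), NaH (2.5 equiv), THF/DMF, 0 °C; then 4, 0 °C → rt
Reagents that add atoms: none
Why: Malonic ester alkylation of a benzylic chloride activated by ortho and para methoxy groups; excess malonate suppresses dialkylation, and sodiomalonate is too weak a base to enolise the hindered aryl ketone.

Step 4
Reactants: 6 dimethyl 2-[(2,4,6-trimethoxy-3-methyl-5-propanoylphenyl)methyl]propanedioate
Product: 7 3-methoxy-3-oxo-2-[(2,4,6-trimethoxy-3-methyl-5-propanoylphenyl)methyl]propanoic acid (racemic)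
Conditions: KOH (1.0 equiv), MeOH, 0 °C → rt; then 1 M HCl to pH 2 at 0 °C
Reagents that add atoms: potassium hydroxide, [K+].[OH-]
Why: Mono-saponification of a malonic diester; the carboxylate formed deactivates the remaining ester, the two esters are equivalent so only mono versus double hydrolysis matters, and the half-acid is kept cold to avoid decarboxylation.

Step 5
Reactants: 7 3-methoxy-3-oxo-2-[(2,4,6-trimethoxy-3-methyl-5-propanoylphenyl)methyl]propanoic acid; 8 heptane-3,5-dione
Product: 10 methyl 2-[(2,4,6-trimethoxy-3-methyl-5-propanoylphenyl)methyl]-3,5-dioxo-4-propanoylheptanoate (racemic), via malonic half-ester chloride 9 (not isolated)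
Conditions: (COCl)2 (1.3 equiv), DMF (cat.), CH2Cl2, 0 °C → rt, evaporate; then 8 (1.2 equiv), MgCl2 (1.2 equiv), pyridine (2.5 equiv), CH2Cl2, 0 °C → rt; 1 M HCl work-up
Reagents that add atoms: oxalyl chloride, O=C(Cl)C(Cl)=O (supplies the chlorine of 9; none of its atoms remain in 10)
Why: Acid chloride formation followed by C-acylation of a magnesium-chelated 1,3-diketone enolate (soft enolisation with MgCl2 and an amine base); chelation of both diketone oxygens leaves carbon as the nucleophilic site and holds the triacylmethane product as its magnesium chelate, and the symmetry of 8 removes any regiochemical question.

Step 6
Reactants: 10 methyl 2-[(2,4,6-trimethoxy-3-methyl-5-propanoylphenyl)methyl]-3,5-dioxo-4-propanoylheptanoate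
Product: 11 1-{2,4,6-trihydroxy-3-methyl-5-[(2,4,6-trimethoxy-3-methyl-5-propanoylphenyl)methyl]phenyl}propan-1-one
Conditions: KOtBu (4 equiv), THF/t-BuOH (5:1), 0.01 M, argon, 0 → 60 °C; then 1 M HCl, 0 °C
Reagents that add atoms: none
Why: Intramolecular Claisen (Dieckmann-type) condensation of a ketone enolate with an ester, the reaction type that turns 5-oxo esters into cyclohexane-1,3-diones and polyketo esters into acylphloroglucinols. tert-Butoxide removes the triacylmethane proton and then, reversibly, the proton at chain C2 between ester and ketone; this dianion is the resting state and shields the ester from the enolate oxygens, which should suppress lactonisation to a 4-hydroxy-2-pyrone. Because tert-butanol keeps all C–H sites in equilibrium, a small share of the isomeric dianion with C2 protonated and one propionyl group enolised is always present, and its α-carbon adds to the methyl ester in a 6-(enolendo)-exo-trig closure that forms the ring C3–C4 bond. This is the only ring size open to any carbanion of the chain, since every other carbonyl would give a four-membered ring and the ring-B ketone enolate could reach only a meta-bridged eight-membered ring. Loss of methoxide and proton shifts give the aromatic triphenoxide, which is irreversible and drains the equilibrium. The two propionyl groups are constitutionally equivalent, so whichever closes the same ring forms and the other remains as the ring-A ketone; no stereocentre is created and the one at C2 disappears. A hindered alkoxide is used instead of methoxide to hold back retro-Claisen cleavage of the triacylmethane, and ring B, having no free phenol, cannot enter quinone-methide exchange of the bridge under base.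

Step 7
Reactants: 11 1-{2,4,6-trihydroxy-3-methyl-5-[(2,4,6-trimethoxy-3-methyl-5-propanoylphenyl)methyl]phenyl}propan-1-one
Product: 12 1-{2,4,6-trihydroxy-3-[(2,4-dihydroxy-6-methoxy-5-methyl-3-propanoylphenyl)methyl]-5-methylphenyl}propan-1-one (CNP0215809.0)
Conditions: BCl3 (1 M in CH2Cl2, 6–8 equiv), CH2Cl2, −78 → 0 °C; cold MeOH/H2O quench
Reagents that add atoms: none
Why: Chelation-controlled Lewis-acid cleavage of aryl methyl ethers; BCl3 bound at the C3' carbonyl is delivered to the two flanking methoxy oxygens through six-membered chelates and chloride removes the methyl groups, while the C6' methoxyl has no such anchor and the ring-A phenols only form borates that hydrolyse on work-up.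

## Compound list

1 | 2,4,6-trimethoxytoluene | Cc1c(OC)cc(OC)cc1OC | starting material
2 | propionyl chloride | CCC(Cl)=O | starting material
3 | 1-(2,4,6-trimethoxy-3-methylphenyl)propan-1-one | CCC(=O)c1c(OC)cc(OC)c(C)c1OC | intermediate
4 | 1-[3-(chloromethyl)-2,4,6-trimethoxy-5-methylphenyl]propan-1-one | CCC(=O)c1c(OC)c(C)c(OC)c(CCl)c1OC | intermediate
5 | dimethyl malonate | COC(=O)CC(=O)OC | starting material
6 | dimethyl 2-[(2,4,6-trimethoxy-3-methyl-5-propanoylphenyl)methyl]propanedioate | COC(=O)C(Cc1c(OC)c(C(=O)CC)c(OC)c(C)c1OC)C(=O)OC | intermediate
7 | 3-methoxy-3-oxo-2-[(2,4,6-trimethoxy-3-methyl-5-propanoylphenyl)methyl]propanoic acid (racemic) | COC(=O)C(Cc1c(OC)c(C(=O)CC)c(OC)c(C)c1OC)C(=O)O | intermediate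
8 | heptane-3,5-dione | CCC(=O)CC(=O)CC | starting material
9 | methyl 3-chloro-3-oxo-2-[(2,4,6-trimethoxy-3-methyl-5-propanoylphenyl)methyl]propanoate (racemic, not isolated) | COC(=O)C(Cc1c(OC)c(C(=O)CC)c(OC)c(C)c1OC)C(Cl)=O | intermediate
10 | methyl 2-[(2,4,6-trimethoxy-3-methyl-5-propanoylphenyl)methyl]-3,5-dioxo-4-propanoylheptanoate (racemic) | COC(=O)C(Cc1c(OC)c(C(=O)CC)c(OC)c(C)c1OC)C(=O)C(C(=O)CC)C(=O)CC | intermediate
11 | 1-{2,4,6-trihydroxy-3-methyl-5-[(2,4,6-trimethoxy-3-methyl-5-propanoylphenyl)methyl]phenyl}propan-1-one | CCC(=O)c1c(O)c(C)c(O)c(Cc2c(OC)c(C(=O)CC)c(OC)c(C)c2OC)c1O | intermediate
12 | 1-{2,4,6-trihydroxy-3-[(2,4-dihydroxy-6-methoxy-5-methyl-3-propanoylphenyl)methyl]-5-methylphenyl}propan-1-one | CCC(=O)c1c(O)c(C)c(O)c(Cc2c(O)c(C(=O)CC)c(O)c(C)c2OC)c1O | target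

## Step count and risk

Total step count: 7. Longest linear sequence: 7 steps (1 → 12); compounds 2, 5 and 8 enter as purchased reagents.

**Step 6 (key step).** Three processes could defeat the closure:

- lactonisation through an enolate oxygen, which would outrun C-acylation if the monoanion rather than the C2 enolate is the species that reacts;
- retro-Claisen fragmentation of the triacylmethane by the methoxide set free during the reaction;
- stalling, if the productive propionyl enolate is too sparsely populated beside the unreactive polyanion.

The fallback gives up ring construction in favour of ring coupling. It sets out from 3: exhaustive ether cleavage with BBr3 (CH2Cl2, −78 °C → rt) gives 1-(2,4,6-trihydroxy-3-methylphenyl)propan-1-one F1. Friedel–Crafts benzylation of F1 with chloride 4 (hexafluoroisopropanol, or catalytic ZnCl2 in dioxane) then gives 11, where the route resumes at step 7. F1 has a single free ring carbon and the ring of 4 is fully substituted, so neither regiochemistry nor self-alkylation of 4 arises. Any O-benzyl ether of this electron-rich type should rearrange to the C-benzyl phenol under the same acidic conditions.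

**Step 7.** The ether cleavage may be unselective in either direction. It may stop after one methoxyl, since the first boron phenoxide ties up the carbonyl. It may also go on to the C6' methoxyl, which is twisted out of conjugation by its two neighbours and therefore more Lewis basic than an ordinary anisole. Acid-induced migration of the bridge is a further hazard. The fallback uses the near-symmetry of the target. It sets out from 11: BBr3 in excess removes all three methyl groups to give the symmetric hexaphenol 1-{2,4,6-trihydroxy-3-methyl-5-[(2,4,6-trihydroxy-3-methyl-5-propanoylphenyl)methyl]phenyl}propan-1-one F2. One equivalent of trimethylsilyldiazomethane (toluene/MeOH, 0 °C) then methylates one para hydroxyl, which on each ring is the only hydroxyl not chelated to a ketone, to give 12. Because the two rings of F2 are identical, either para hydroxyl leads to 12; unreacted F2 would be recycled and the dimethyl ether separated.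

**Step 2.** The product chloride may alkylate unreacted 3 to give a diarylmethane, and the labile chloride may solvolyse during isolation. The fallback avoids a benzylic halide altogether. It sets out from 3: Rieche formylation (Cl2CHOMe, TiCl4, CH2Cl2, 0 °C) gives 2,4,6-trimethoxy-3-methyl-5-propanoylbenzaldehyde F3. Knoevenagel condensation with 5 (piperidine, AcOH, toluene, reflux with water removal) gives dimethyl 2-[(2,4,6-trimethoxy-3-methyl-5-propanoylphenyl)methylidene]propanedioate F4. Hydrogenation of the conjugated double bond (H2, Pd/C, EtOAc), which the hindered aryl ketone should survive, gives 6, where the route resumes at step 4.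

**Step 5.** The α-branched acid chloride 9 has an acidic hydrogen and may go to a ketene that dimerises instead of acylating. O-acylation of the diketone may compete, and half-acid 7 may decarboxylate during activation. The fallback reverses the order of bond formation in the chain. It sets out from 8: acylation with commercial methyl malonyl chloride under the same MgCl2/pyridine conditions gives methyl 3,5-dioxo-4-propanoylheptanoate F5. Its dianion (NaH, 2.2 equiv, THF/DMF) is then alkylated by chloride 4 at the less stabilised C2 to give 10, where the route resumes at step 6. Steps 3 and 4 are then not needed.

## Further compounds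

F1 | step 6 | 1-(2,4,6-trihydroxy-3-methylphenyl)propan-1-one | CCC(=O)c1c(O)cc(O)c(C)c1O
F2 | step 7 | 1-{2,4,6-trihydroxy-3-methyl-5-[(2,4,6-trihydroxy-3-methyl-5-propanoylphenyl)methyl]phenyl}propan-1-one | CCC(=O)c1c(O)c(C)c(O)c(Cc2c(O)c(C(=O)CC)c(O)c(C)c2O)c1O
F3 | step 2 | 2,4,6-trimethoxy-3-methyl-5-propanoylbenzaldehyde | CCC(=O)c1c(OC)c(C)c(OC)c(C=O)c1OC
F4 | step 2 | dimethyl 2-[(2,4,6-trimethoxy-3-methyl-5-propanoylphenyl)methylidene]propanedioate | COC(=O)C(=Cc1c(OC)c(C(=O)CC)c(OC)c(C)c1OC)C(=O)OC
F5 | step 5 | methyl 3,5-dioxo-4-propanoylheptanoate | COC(=O)CC(=O)C(C(=O)CC)C(=O)CC
A1 | alternative 1 | 1-(6-hydroxy-2,4-dimethoxy-3-methylphenyl)propan-1-one | CCC(=O)c1c(O)cc(OC)c(C)c1OC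
A2 | alternative 1 | 3,5-dimethoxy-4-methyl-2-(trimethylsilyl)phenyl trifluoromethanesulfonate | COc1cc(OS(=O)(=O)C(F)(F)F)c([Si](C)(C)C)c(OC)c1C
A3 | alternative 1 | propionic acid | CCC(=O)O
A4 | alternative 1 | 1-(2,6-dihydroxy-4-methoxy-3-methylphenyl)propan-1-one | CCC(=O)c1c(O)cc(OC)c(C)c1O
A5 | alternative 2 | 5-ethoxy-2-methyl-3-(triisopropylsilyloxy)-4-[(2,4,6-trimethoxy-3-methylphenyl)methyl]phenol | CCOc1cc(O)c(C)c(O[Si](C(C)C)(C(C)C)C(C)C)c1Cc1c(OC)cc(OC)c(C)c1OC
A6 | alternative 2 | 3-ethoxy-4-[(2,4,6-trimethoxy-3-methylphenyl)methyl]cyclobut-2-en-1-one (racemic) | CCOC1=CC(=O)C1Cc1c(OC)cc(OC)c(C)c1OC
A7 | alternative 2 | triisopropyl(prop-1-yn-1-yloxy)silane | CC#CO[Si](C(C)C)(C(C)C)C(C)C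
A8 | alternative 3 | 1-(2-ethoxy-6-hydroxy-4-methoxy-5-methylphenyl)propan-1-one | CCC(=O)c1c(O)c(C)c(OC)cc1OCC
A9 | alternative 3 | [(1,3-dimethoxy-2-methylbuta-1,3-dien-1-yl)oxy]trimethylsilane | COC(=C)C(C)=C(OC)O[Si](C)(C)C
A10 | alternative 3 | 1-ethoxypent-1-yn-3-one | CCOC#CC(=O)CC
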